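**Retrosynthetic overview**

1. Numbering: ring A (dibromo ring) is C1 (CH2OH), C2 (Br), C3 (O‑aryl), C4 (OH), C5 (Br), C6 (H); ring B is C1' (ether O), C2' (CH2OH), C3' (H), C4' (Br), C5' (OH), C6' (OH). The strategy rests on this feature: C1 is para to C4–OH and C2' is para to C5'–OH, and every position ortho to these two phenols (C3/C5 and C4'/C6') is substituted.
2. 13 ⇒ 12 ⇒ 11: the two benzylic alcohols come from aldehydes (NaBH4) and O6'–H from an O6' methyl ether (BBr3).
3. Key disconnection 11 ⇒ 8 + 2 C1 units: the C1–CHO and C2'–CHO bonds are made together by twofold Duff formylation para to the two free phenols of tribromo bis‑phenol 8.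
4. 8 ⇒ 3 + 4: the ether bond C3–O–C1' is made by SNAr on 3,6‑dibromo‑2‑fluorobenzaldehyde, whose formyl group is then converted into C4–OH by Baeyer–Villiger oxidation; 3 ⇒ 1 by monotosylation and para‑bromination.
5. No ring is formed: ring B is bought as 1 and ring A as 4, and they are joined in step 3.

Key step: step 5

Remark: the target has no stereocentre and the diaryl ether axis is taken as freely rotating, so the compound is achiral and needs no stereocontrol.
Remark: 3,6‑dibromo‑2‑fluorobenzaldehyde (4) is taken to be a purchasable building block.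

**Route**

Step 1
Reactants: 1 2‑methoxybenzene‑1,3‑diol (2‑methoxyresorcinol)
Product: 2 3‑hydroxy‑2‑methoxyphenyl 4‑methylbenzenesulfonate
Conditions: TsCl (0.95 equiv, slow addition), K2CO3, acetone, 0 °C → rt
Reagents that add atoms: p‑toluenesulfonyl chloride, Cc1ccc(cc1)S(Cl)(=O)=O
Why: Desymmetrising O‑sulfonylation of a C2‑symmetric diol with a slight deficit of sulfonyl chloride should give mainly the mono‑tosylate, with unreacted 1 and the bis‑tosylate easily separated.

Step 2
Reactants: 2 3‑hydroxy‑2‑methoxyphenyl 4‑methylbenzenesulfonate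
Product: 3 6‑bromo‑3‑hydroxy‑2‑methoxyphenyl 4‑methylbenzenesulfonate
Conditions: NBS (1.0 equiv), MeCN, −20 → 0 °C
Reagents that add atoms: N‑bromosuccinimide, BrN1C(=O)CCC1=O
Why: Electrophilic aromatic bromination directed by the only strong donor, the free phenol, should go para to OH (ortho to the weakly donating sulfonate oxygen), as is usual for 2‑alkoxyphenols with NBS in acetonitrile.

Step 3
Reactants: 3 6‑bromo‑3‑hydroxy‑2‑methoxyphenyl 4‑methylbenzenesulfonate; 4 3,6‑dibromo‑2‑fluorobenzaldehyde
Product: 5 6‑bromo‑3‑(3,6‑dibromo‑2‑formylphenoxy)‑2‑methoxyphenyl 4‑methylbenzenesulfonate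
Conditions: K2CO3, DMF, 70 °C
Reagents that add atoms: none
Why: SNAr through a Meisenheimer adduct: the phenoxide of 3 displaces the fluoride activated by the ortho formyl group, fluoride leaving much faster than the ortho bromide, and the aryl sulfonate tolerates carbonate.

Step 4
Reactants: 5 6‑bromo‑3‑(3,6‑dibromo‑2‑formylphenoxy)‑2‑methoxyphenyl 4‑methylbenzenesulfonate
Product: 8 6‑bromo‑3‑(3,6‑dibromo‑2‑hydroxyphenoxy)‑2‑methoxyphenol, via aryl formate 6 (not isolated), via phenol tosylate 7 (not isolated)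
Conditions: mCPBA, CH2Cl2, 0 °C → rt; aq. Na2S2O3/NaHCO3 wash, evaporate; then 2 M NaOH, 1,4‑dioxane, 80 °C (N2); aq. HCl
Reagents that add atoms: m‑chloroperbenzoic acid, OOC(=O)c1cccc(Cl)c1
Why: Baeyer–Villiger (Dakin‑type) oxidation in which the aryl group carrying the ortho aryloxy donor migrates in the Criegee adduct to give formate 6, after which hydroxide cleaves the formate and then the sulfonate at S–O to free both phenols.

Step 5
Reactants: 8 6‑bromo‑3‑(3,6‑dibromo‑2‑hydroxyphenoxy)‑2‑methoxyphenol; 9 hexamethylenetetramine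
Product: 11 2,5‑dibromo‑3‑(4‑bromo‑6‑formyl‑3‑hydroxy‑2‑methoxyphenoxy)‑4‑hydroxybenzaldehyde, via bis‑iminium Duff intermediate 10 (not isolated)
Conditions: 9 (6 equiv), TFA, reflux, 24 h; then 3 M aq. HCl, 50 °C
Reagents that add atoms: water, O
Why: Duff formylation: protonated hexamethylenetetramine opens to an N‑methyleneiminium ion that attacks each ring by electrophilic aromatic substitution, the benzylic amines formed are dehydrogenated by hydride transfer to a further iminium unit, and the resulting aryl–CH=N+ ions (10) are hydrolysed by aqueous acid to the two aldehydes. The closest known reaction type is the para‑formylation of 2,6‑disubstituted phenols (dialkyl, dimethoxy, dihalo) with hexamethylenetetramine in trifluoroacetic acid. No ring closes and no stereocentre forms; the two new bonds are C1–CHO on ring A and C2'–CHO on ring B. The selectivity needed is attack para to each free OH and not para to an ether oxygen (C6 on ring A, C3' on ring B); the hydroxyl is the strongest donor on each ring, its two ortho positions are blocked (C3–OAr/C5–Br and C4'–Br/C6'–OMe), the doubly flanked O6' methyl ether is twisted out of conjugation and cannot act as a second phenol, and C2' is further activated by the ortho ether oxygen on C1'. Cyclisation of a benzylic cation onto the other ring is excluded because C2 and C4, the positions ortho to the ether bridge on ring A, are substituted. Excess reagent and long heating should offset the deactivation by three bromines, and the first formyl group deactivates only its own ring.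

Step 6
Reactants: 11 2,5‑dibromo‑3‑(4‑bromo‑6‑formyl‑3‑hydroxy‑2‑methoxyphenoxy)‑4‑hydroxybenzaldehyde
Product: 12 2,5‑dibromo‑3‑(4‑bromo‑6‑formyl‑2,3‑dihydroxyphenoxy)‑4‑hydroxybenzaldehyde
Conditions: BBr3 (6 equiv), CH2Cl2, −78 °C → rt; ice‑water
Reagents that add atoms: none
Why: Lewis‑acid aryl methyl ether cleavage (bromide attacks the methyl of the boron‑complexed ether, helped by the neighbouring aryloxyborane at O5'), which aryl aldehydes, aryl bromides and the diaryl ether tolerate, and which is placed before the reduction because benzylic alcohols would be converted into benzylic bromides.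

Step 7
Reactants: 12 2,5‑dibromo‑3‑(4‑bromo‑6‑formyl‑2,3‑dihydroxyphenoxy)‑4‑hydroxybenzaldehyde
Product: 13 3‑bromo‑6‑[3,6‑dibromo‑2‑hydroxy‑5‑(hydroxymethyl)phenoxy]‑5‑(hydroxymethyl)benzene‑1,2‑diol
Conditions: NaBH4 (5 equiv), THF/H2O, 0 °C; aq. NH4Cl (pH about 6), cold extraction
Reagents that add atoms: none
Why: Borohydride reduction of both aryl aldehydes leaves the aryl bromides untouched, and a cold, near‑neutral, alcohol‑free work‑up should prevent quinone‑methide chemistry (etherification, oligomerisation, over‑reduction) of the para‑hydroxybenzyl alcohols.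

**Compound list**

1 | 2‑methoxybenzene‑1,3‑diol (2‑methoxyresorcinol) | COc1c(O)cccc1O | starting material
2 | 3‑hydroxy‑2‑methoxyphenyl 4‑methylbenzenesulfonate | COc1c(O)cccc1OS(=O)(=O)c1ccc(C)cc1 | intermediate
3 | 6‑bromo‑3‑hydroxy‑2‑methoxyphenyl 4‑methylbenzenesulfonate | COc1c(O)ccc(Br)c1OS(=O)(=O)c1ccc(C)cc1 | intermediate
4 | 3,6‑dibromo‑2‑fluorobenzaldehyde | O=Cc1c(F)c(Br)ccc1Br | starting material
5 | 6‑bromo‑3‑(3,6‑dibromo‑2‑formylphenoxy)‑2‑methoxyphenyl 4‑methylbenzenesulfonate | COc1c(OS(=O)(=O)c2ccc(C)cc2)c(Br)ccc1Oc1c(C=O)c(Br)ccc1Br | intermediate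
6 | 6‑bromo‑3‑[3,6‑dibromo‑2‑(formyloxy)phenoxy]‑2‑methoxyphenyl 4‑methylbenzenesulfonate | COc1c(OS(=O)(=O)c2ccc(C)cc2)c(Br)ccc1Oc1c(OC=O)c(Br)ccc1Br | intermediate (not isolated)
7 | 6‑bromo‑3‑(3,6‑dibromo‑2‑hydroxyphenoxy)‑2‑methoxyphenyl 4‑methylbenzenesulfonate | COc1c(OS(=O)(=O)c2ccc(C)cc2)c(Br)ccc1Oc1c(O)c(Br)ccc1Br | intermediate (not isolated)
8 | 6‑bromo‑3‑(3,6‑dibromo‑2‑hydroxyphenoxy)‑2‑methoxyphenol | COc1c(O)c(Br)ccc1Oc1c(O)c(Br)ccc1Br | intermediate
9 | hexamethylenetetramine | C1N2CN3CN1CN(C2)C3 | starting material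
10 | bis‑iminium Duff intermediate (written in its simplest form as the bis‑aldimine; in the acid each nitrogen is protonated and can still carry a fragment of the cage) | COc1c(O)c(Br)cc(C=N)c1Oc1c(O)c(Br)cc(C=N)c1Br | intermediate (not isolated)
11 | 2,5‑dibromo‑3‑(4‑bromo‑6‑formyl‑3‑hydroxy‑2‑methoxyphenoxy)‑4‑hydroxybenzaldehyde | COc1c(O)c(Br)cc(C=O)c1Oc1c(O)c(Br)cc(C=O)c1Br | intermediate
12 | 2,5‑dibromo‑3‑(4‑bromo‑6‑formyl‑2,3‑dihydroxyphenoxy)‑4‑hydroxybenzaldehyde | O=Cc1cc(Br)c(O)c(Oc2c(C=O)cc(Br)c(O)c2O)c1Br | intermediate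
13 | 3‑bromo‑6‑[3,6‑dibromo‑2‑hydroxy‑5‑(hydroxymethyl)phenoxy]‑5‑(hydroxymethyl)benzene‑1,2‑diol | OCc1cc(Br)c(O)c(Oc2c(CO)cc(Br)c(O)c2O)c1Br | target

**Step count**

Total step count: 7. Longest linear sequence: 7 steps (1 → 13); 4 and 9 enter as purchased materials.

**Steps most likely to fail**

Step 5 (key step). The electrophilic substitution may stall on the bromine‑deactivated rings, stopping at mono‑formylation, or may go partly para to an ether oxygen. Fallback: starting from 8, twofold iodination para to each phenol (NIS, cat. TFA, MeCN, 0 °C) should give 6‑bromo‑3‑(3,6‑dibromo‑2‑hydroxy‑5‑iodophenoxy)‑4‑iodo‑2‑methoxyphenol F1. Both phenols are then deprotonated with MeMgCl (THF, −20 °C), and iodine–magnesium exchange with i‑PrMgCl·LiCl (iodide exchanges much faster than bromide; the temperature is kept low so the ortho‑bromoaryl Grignard does not eliminate) followed by DMF and aqueous HCl would return to the route at 11.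

Step 4. In the Criegee adduct hydride may migrate in place of the bromine‑deactivated aryl group, which would lead to the benzoic acid and not the formate. Fallback: starting from 5, MeMgBr (THF, −78 °C) should give racemic 6‑bromo‑3‑[3,6‑dibromo‑2‑(1‑hydroxyethyl)phenoxy]‑2‑methoxyphenyl 4‑methylbenzenesulfonate F2, and Dess–Martin oxidation 3‑(2‑acetyl‑3,6‑dibromophenoxy)‑6‑bromo‑2‑methoxyphenyl 4‑methylbenzenesulfonate F3. Baeyer–Villiger oxidation of this methyl ketone with trifluoroperacetic acid (urea–H2O2, TFAA, Na2HPO4, CH2Cl2), where methyl cannot compete with aryl migration, should give 3‑(2‑acetoxy‑3,6‑dibromophenoxy)‑6‑bromo‑2‑methoxyphenyl 4‑methylbenzenesulfonate F4. The same hot NaOH/dioxane treatment then cleaves acetate and sulfonate and returns to the route at 8.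

Step 2. Bromination may occur partly ortho to the free hydroxyl, or twice, which would place the bromine on the wrong carbon in an isomer that is hard to separate. Fallback: starting from 1, monobromination (NBS, MeCN, −20 °C) can give only one monobromide at an activated position by symmetry, 4‑bromo‑2‑methoxybenzene‑1,3‑diol F5. Its dianion (NaH, 2.1 equiv, DMF) should react with 4 (1.0 equiv) at the more basic and less hindered oxygen para to bromine, giving 3,6‑dibromo‑2‑(4‑bromo‑3‑hydroxy‑2‑methoxyphenoxy)benzaldehyde F6. Tosylation of the remaining phenol (TsCl, Et3N, CH2Cl2) returns to the route at 5.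

**Further compounds**

F1 | step 5 | 6‑bromo‑3‑(3,6‑dibromo‑2‑hydroxy‑5‑iodophenoxy)‑4‑iodo‑2‑methoxyphenol | COc1c(O)c(Br)cc(I)c1Oc1c(O)c(Br)cc(I)c1Br
F2 | step 4 | 6‑bromo‑3‑[3,6‑dibromo‑2‑(1‑hydroxyethyl)phenoxy]‑2‑methoxyphenyl 4‑methylbenzenesulfonate (racemic) | COc1c(OS(=O)(=O)c2ccc(C)cc2)c(Br)ccc1Oc1c(C(C)O)c(Br)ccc1Br
F3 | step 4 | 3‑(2‑acetyl‑3,6‑dibromophenoxy)‑6‑bromo‑2‑methoxyphenyl 4‑methylbenzenesulfonate | COc1c(OS(=O)(=O)c2ccc(C)cc2)c(Br)ccc1Oc1c(C(C)=O)c(Br)ccc1Br
F4 | step 4 | 3‑(2‑acetoxy‑3,6‑dibromophenoxy)‑6‑bromo‑2‑methoxyphenyl 4‑methylbenzenesulfonate | COc1c(OS(=O)(=O)c2ccc(C)cc2)c(Br)ccc1Oc1c(OC(C)=O)c(Br)ccc1Br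
F5 | step 2 | 4‑bromo‑2‑methoxybenzene‑1,3‑diol | COc1c(O)ccc(Br)c1O
F6 | step 2 | 3,6‑dibromo‑2‑(4‑bromo‑3‑hydroxy‑2‑methoxyphenoxy)benzaldehyde | COc1c(O)c(Br)ccc1Oc1c(C=O)c(Br)ccc1Br
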